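## The problem

The target is an 8-O-4' neolignan. Ring A is a guaiacyl ring (C1–C6) carrying the chain C7–C8–C9. The C8 oxygen is the phenolic oxygen at C4' of a syringyl ring B, which bears a hydroxyacetyl group (C7'(=O)–C8'H2OH) at C1'. No ring has to be built. The work lies in the C8–O–C4' ether, in the three-carbon chain, and in two adjacent stereocentres: C7 (R, benzylic carbinol) and C8 (S, aryl ether), which stand in the erythro relation. C8 is the centre to set first, by absolute control. Once C7 passes through a ketone, the C8 aryloxy group can steer hydride to C7, whereas a C7 carbinol offers no comparable handle for forming the C8–O bond. Three functions are fragile: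

- the C7 hydroxyl para to the free ring A phenol, which acid ionises through a quinone methide, with epimerisation or solvolysis;
- any C7 ketone next to C8, where base epimerises C8 or expels the C9 oxygen;
- the α-hydroxy ketone on ring B, which is sensitive to base and oxidants.

Ring B needs its carbon substituent exactly para to the ether oxygen. The enabling feature is that C8 is a CH bearing the aryl ether oxygen, placed between C9 (which can be a carboxylic acid) and C7 (benzylic and para to the ring A oxygen). C8 is therefore the α-carbon of an α-aryloxy acid that hydrogenation of a C7=C8 acrylic acid can create, and C7 can be oxygenated afterwards by benzylic hydride abstraction.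

## Retrosynthesis

**Protecting groups (24 ⇐ 23 ⇐ 22).** Only O–Si and O–CH2Ph bonds are cut. Target 24 tolerates acid least, so the last operation is buffered fluoride on the bis-silyl ether 23 (C7–O–TBS, C9–O–TBDPS). The ring A phenol must remain an electron donor during the benzylic oxidation and survive base, borane and organolithium. An alkyl-type ether is therefore needed; benzyl is preferred to an acetal ether, which would need acid at the end. The benzyl groups of 22 (ring A and glycolyl oxygen) are removed by hydrogenolysis while C7–O is still silylated, so the benzylic C–O bond is not at risk.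

**C1'–C7' bond (22 ⇐ 16 + 19).** Friedel–Crafts acylation would attack the more nucleophilic ring A. A ketone carried from the start would not survive borane and hydride. A bromine at C1', carried from phenol 1, fixes the position unambiguously. The forward step asks for bromine–lithium exchange on 16 and acylation of aryllithium 20 by Weinreb amide 19, whose chelated adduct 21 prevents over-addition. Amide 19 comes in one step from acid chloride 17 and amine salt 18.

**C7–H bond and the C7 stereocentre (16 ⇐ 15 ⇐ 14).** The carbinol 15 is traced to ketone 14, so that C8 controls C7. Two models give opposite results: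

- In the non-chelated polar Felkin–Anh arrangement the aryloxy group is antiperiplanar to the incoming hydride; with 8S this leads to 7S (threo).
- In a five-membered chelate of the carbonyl oxygen and the C8 aryloxy oxygen, hydride enters past H8 and gives 7R (erythro, anti along Ar–C7–C8–C9).

A chelating hydride, Zn(BH4)2, is therefore specified. The C9 oxygen sits under a bulky, poorly coordinating TBDPS group so that the aryloxy oxygen is the only chelating site. Silylation of 15 gives 16.

**C7=O from C7H2 (14 ⇐ 12).** The C7–O bond is cut back to a methylene. This is the price of the hydrogenation, which leaves C7 as CH2. The para benzyloxy group of ring A makes hydride abstraction by DDQ possible, and water supplies the oxygen. The oxidation is placed after reduction of C9, because a C9 acid would give a β-keto acid that decarboxylates. The medium is non-basic, so C8 in 14 should keep its configuration. TBDPS is chosen at C9 because it withstands the acidic hydroquinone by-product.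

**Oxidation-level adjustment (12 ⇐ 11 ⇐ 10).** Acid 10 is reduced by borane, which leaves the aryl bromide and benzyl ether alone, and alcohol 11 is silylated.

**C7–H and C8–H bonds (10 ⇐ 9).** This is the strategic cut. Against an auxiliary-based alkylation or a resolution, the hydrogenation is catalytic and builds C8 as a configurationally robust, crystallisable α-aryloxy acid. It asks for the geometrically pure Z acid 9 and a catalyst that tolerates C–Br and O–benzyl.

**C7=C8 bond (9 ⇐ 8 ⇐ 6 ⇐ 3 + 4).** The alkene is cut to ester 3 and purchased O-benzylvanillin 4. Aldol addition gives 6, and elimination through mesylate 7 gives the conjugated ester 8. The isomer with aryl trans to the carboxyl group (Z) should predominate as the more stable one. Saponification and crystallisation give 9.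

**C–O ether bond (3 ⇐ 1 + 2).** The hindered syringyl-type phenol 1 is alkylated at a primary carbon of bromoacetate 2. Forming this ether late, at the secondary C8, would require displacement by a doubly ortho-substituted phenol next to a benzylic centre, which is far less reliable.

## Roads not taken

**Alternative 1:** The cut is the C1'–C7' bond, with ring B carrying only hydrogen at C1'. In the protected ether A1 (acetonide over O7/O9, silyl on the ring A phenol), C1' is the only aromatic C–H without an ortho substituent. Sterically governed borylation with [Ir(OMe)(cod)]2, 4,4'-di-tert-butyl-2,2'-bipyridine and B2pin2 should therefore give boronate A2. Zerovalent palladium, Pd(PPh3)4, would then couple A2 with acetoxyacetyl chloride A3 to give ketone A4.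

- Merits: no halogen is carried through the route, no cryogenic organolithium is needed, and syringol itself serves as ring B.
- Weak points: the acyl coupling of a crude boronate with an α-acyloxy acid chloride (ketene formation, decarbonylation) is the least documented link. The acetonide and acetate of A4 need acid and base at the end, where the C7 carbinol and the α-hydroxy ketone are most exposed. The step also says nothing about C7 and C8; it is an endgame tactic, and a stereodefining sequence is still required.
- Comparison: on the C1' problem alone this road is arguably the more elegant. The chosen plan sets against it the regiochemical certainty of a bromide present from the first step, a textbook acyl transfer, and a neutral final deprotection.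

**Alternative 2:** The cut is C7–O and C8–H across a Z aryl enol ether A5. Monoisopinocampheylborane would add boron to C7 and hydrogen to C8 on one face, and alkaline H2O2 would give the erythro 7R,8S alcohol A6.

- Merits: both stereocentres arise in one operation. The erythro relation follows from syn addition to the Z alkene. No benzylic C–H oxidation is needed, and C8 never sits beside a C7 ketone. In these respects it is better than the chosen plan.
- Weak points: the C7 borane carries a β-aryloxy group and can collapse by β-elimination, losing ring B. The trisubstituted Z enol ether A5 has no straightforward stereoselective synthesis. A stoichiometric chiral borane is required, and its selectivity on an electron-rich aryl enol ether is uncertain.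
- Comparison: the chosen plan sets against it a catalytic enantio-determining step on a documented substrate class, a Z precursor from a simple condensation, and an intermediate acid whose enantiomeric purity can be upgraded by crystallisation. It pays with the oxidation–reduction detour at C7.

**Alternative 3:** The cut is the C8–C9 bond. The Z trimethylsilyl enol ether A8 of α-aryloxy ketone A7 would react with aqueous formaldehyde A9 under Sc(OTf)3 and a chiral 2,2'-bipyridine diol to give the C8-configured β-hydroxy ketone A10.

- Merits: A7 is available in one alkylation. C7 is already at the ketone level, so no C–H oxidation is needed, and the route is several steps shorter than the chosen one.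
- Weak points: the stereocentre is born α to an aryl ketone, in aqueous Lewis-acidic medium, as a free β-hydroxy ketone. Enolisation and retro-aldol loss of A9 threaten it from the moment it forms. The catalytic hydroxymethylation is established for α-alkyl aryl ketone enol ethers, not for α-aryloxy ones.
- Comparison: the chosen plan also passes through a C7 ketone (14), but with C9 silylated and under non-basic conditions, and only after C8 has been secured and purified as an acid. It sets stronger precedent for the enantio-determining step against the shorter length of this road.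

Key step: step 5

Remark: the antipode of the spiro ligand in step 5 is the one that delivers the 2R acid; both antipodes are accessible, and the choice would be fixed by an analytical-scale run.

## Route

Step 1
Reactants: 1 4-bromo-2,6-dimethoxyphenol; 2 ethyl bromoacetate
Product: 3 ethyl 2-(4-bromo-2,6-dimethoxyphenoxy)acetate
Conditions: K2CO3, acetone, reflux
Reagents that add atoms: none
Why: Williamson etherification of a phenoxide with a primary α-halo ester; the two ortho methoxy groups slow but do not prevent attack on this unhindered, activated electrophile.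

Step 2
Reactants: 3 ethyl 2-(4-bromo-2,6-dimethoxyphenoxy)acetate; 4 4-(benzyloxy)-3-methoxybenzaldehyde
Product: 6 ethyl 3-[4-(benzyloxy)-3-methoxyphenyl]-2-(4-bromo-2,6-dimethoxyphenoxy)-3-hydroxypropanoate (racemic syn/anti mixture), via lithium ester enolate 5 (not isolated)
Conditions: LiN(iPr)2, THF, −78 °C; then 4, −78 °C; aq. NH4Cl
Reagents that add atoms: none
Why: Aldol addition of an aryloxyacetate lithium enolate to an aromatic aldehyde, the standard entry to arylglycerol β-aryl ether skeletons; both new centres are erased in step 3, so the diastereomer mixture is used as such.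

Step 3
Reactants: 6 ethyl 3-[4-(benzyloxy)-3-methoxyphenyl]-2-(4-bromo-2,6-dimethoxyphenoxy)-3-hydroxypropanoate
Product: 8 ethyl (2Z)-3-[4-(benzyloxy)-3-methoxyphenyl]-2-(4-bromo-2,6-dimethoxyphenoxy)prop-2-enoate, via β-mesyloxy ester 7 (not isolated)
Conditions: MsCl, Et3N, CH2Cl2, 0 °C; then DBU, rt
Reagents that add atoms: none
Why: Mesylation followed by E1cB elimination through the ester enolate; the elimination is not stereospecific and should favour the more stable alkene with ring A trans to the ester (Z), as is usual for 2-alkoxy- and 2-aryloxycinnamates.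

Step 4
Reactants: 8 ethyl (2Z)-3-[4-(benzyloxy)-3-methoxyphenyl]-2-(4-bromo-2,6-dimethoxyphenoxy)prop-2-enoate
Product: 9 (2Z)-3-[4-(benzyloxy)-3-methoxyphenyl]-2-(4-bromo-2,6-dimethoxyphenoxy)prop-2-enoic acid
Conditions: LiOH, THF/MeOH/H2O, rt to 40 °C; then aq. HCl; recrystallisation
Reagents that add atoms: lithium hydroxide, [Li+].[OH-]
Why: Saponification of the conjugated ester by acyl–oxygen cleavage; crystallisation of the acid should remove any E isomer, so that a single alkene geometry enters the key step.

Step 5
Reactants: 9 (2Z)-3-[4-(benzyloxy)-3-methoxyphenyl]-2-(4-bromo-2,6-dimethoxyphenoxy)prop-2-enoic acid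
Product: 10 (2R)-3-[4-(benzyloxy)-3-methoxyphenyl]-2-(4-bromo-2,6-dimethoxyphenoxy)propanoic acid
Conditions: H2 (6 atm), [Ir(cod)(L*)][B(3,5-(CF3)2C6H3)4] (1 mol%; L* = 7-[bis(3,5-di-tert-butylphenyl)phosphino]-7'-(4-benzyl-4,5-dihydrooxazol-2-yl)-1,1'-spirobiindane), Cs2CO3 (0.5 equiv), MeOH, rt; then aq. HCl
Reagents that add atoms: none
Why: This is the carboxyl-directed iridium-catalysed asymmetric hydrogenation of an α-aryloxy α,β-unsaturated acid; the closest known reaction type is the hydrogenation of (Z)-2-aryloxy-3-arylacrylic acids with spiro phosphine-oxazoline iridium catalysts. Under H2 the cod ligand of the monovalent iridium precatalyst is hydrogenated off and a trivalent iridium dihydride forms; the caesium carboxylate of 9 binds through oxygen and holds C7=C8 in the pocket of the rigid spirobiindane ligand. Migratory insertion then most plausibly transfers hydride to C8 and forms an Ir–C7 bond within a five-membered carboxylate chelate, and hydrogenolysis of that bond by a second H2 places the second hydrogen on C7 from the same face. No ring closes. The only new stereocentre, C8, is under catalyst control: the ligand antipode decides which face of the anchored alkene meets the hydride, and because only the Z acid is present one face corresponds to one enantiomer (2R). The step needs enantioface selectivity and chemoselectivity; the first is secured by the carboxylate anchor and the single alkene geometry, the second by the homogeneous iridium hydride, which does not insert into the aryl C–Br bond or cleave the benzyl ether. The two ortho methoxy groups on the aryloxy substituent are the one feature beyond the documented substrates.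

Step 6
Reactants: 10 (2R)-3-[4-(benzyloxy)-3-methoxyphenyl]-2-(4-bromo-2,6-dimethoxyphenoxy)propanoic acid
Product: 11 (2R)-3-[4-(benzyloxy)-3-methoxyphenyl]-2-(4-bromo-2,6-dimethoxyphenoxy)propan-1-ol
Conditions: BH3·THF, THF, 0 °C to rt; then MeOH, aq. work-up
Reagents that add atoms: none
Why: Borane reduction of a carboxylic acid through the acyloxyborane; it is chemoselective over aryl bromide and benzyl ether and does not touch C8.

Step 7
Reactants: 11 (2R)-3-[4-(benzyloxy)-3-methoxyphenyl]-2-(4-bromo-2,6-dimethoxyphenoxy)propan-1-ol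
Product: 12 tert-butyl{[(2R)-3-[4-(benzyloxy)-3-methoxyphenyl]-2-(4-bromo-2,6-dimethoxyphenoxy)propyl]oxy}diphenylsilane
Conditions: TBDPSCl, imidazole, DMF, rt
Reagents that add atoms: tert-butyl(chloro)diphenylsilane, CC(C)(C)[Si](Cl)(c1ccccc1)c1ccccc1
Why: Standard silylation of a primary alcohol; TBDPS is chosen because it resists the acidic conditions of step 8, does not chelate zinc in step 9, and is still fluoride-labile at the end.

Step 8
Reactants: 12 tert-butyl{[(2R)-3-[4-(benzyloxy)-3-methoxyphenyl]-2-(4-bromo-2,6-dimethoxyphenoxy)propyl]oxy}diphenylsilane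
Product: 14 (2S)-1-[4-(benzyloxy)-3-methoxyphenyl]-2-(4-bromo-2,6-dimethoxyphenoxy)-3-[(tert-butyldiphenylsilyl)oxy]propan-1-one, via C7 carbinol 13 (not isolated)
Conditions: DDQ (2.5 equiv), CH2Cl2/H2O (10:1), 0 °C to rt
Reagents that add atoms: water, O
Why: DDQ-mediated benzylic oxidation of a para-alkoxy arylalkane: hydride abstraction from C7 gives a cation stabilised by the ring A benzyloxy group, water traps it to carbinol 13, and a second hydride abstraction gives the aryl ketone, which deactivates ring A against further oxidation. The medium is non-basic, so the C8 stereocentre should persist (its descriptor changes from R to S only because C7 now outranks C9).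

Step 9
Reactants: 14 (2S)-1-[4-(benzyloxy)-3-methoxyphenyl]-2-(4-bromo-2,6-dimethoxyphenoxy)-3-[(tert-butyldiphenylsilyl)oxy]propan-1-one
Product: 15 (1R,2S)-1-[4-(benzyloxy)-3-methoxyphenyl]-2-(4-bromo-2,6-dimethoxyphenoxy)-3-[(tert-butyldiphenylsilyl)oxy]propan-1-ol
Conditions: Zn(BH4)2, Et2O, −30 °C to 0 °C; aq. NH4Cl
Reagents that add atoms: none
Why: Chelation-controlled (Cram chelate) reduction of an α-aryloxy ketone: zinc bridges the carbonyl oxygen and the C8 aryloxy oxygen, and hydride enters the chelate from the face of H8, which sets C7 as R (erythro). The neutral reagent avoids enolisation of 14.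

Step 10
Reactants: 15 (1R,2S)-1-[4-(benzyloxy)-3-methoxyphenyl]-2-(4-bromo-2,6-dimethoxyphenoxy)-3-[(tert-butyldiphenylsilyl)oxy]propan-1-ol
Product: 16 {(1R,2S)-1-[4-(benzyloxy)-3-methoxyphenyl]-2-(4-bromo-2,6-dimethoxyphenoxy)-3-[(tert-butyldiphenylsilyl)oxy]propoxy}(tert-butyl)dimethylsilane
Conditions: TBSOTf, 2,6-lutidine, CH2Cl2, −78 °C to 0 °C
Reagents that add atoms: tert-butyldimethylsilyl trifluoromethanesulfonate, CC(C)(C)[Si](C)(C)OS(=O)(=O)C(F)(F)F
Why: Silyl triflate silylation of a hindered secondary alcohol under buffered conditions; it masks the C7 hydroxyl for the organolithium step and shields the benzylic C–O bond during the later hydrogenolysis.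

Step 11
Reactants: 17 benzyloxyacetyl chloride; 18 N,O-dimethylhydroxylamine hydrochloride
Product: 19 2-(benzyloxy)-N-methoxy-N-methylacetamide
Conditions: pyridine, CH2Cl2, 0 °C to rt
Reagents that add atoms: none
Why: Acylation of N,O-dimethylhydroxylamine by an acid chloride, the standard preparation of a Weinreb amide.

Step 12
Reactants: 16 {(1R,2S)-1-[4-(benzyloxy)-3-methoxyphenyl]-2-(4-bromo-2,6-dimethoxyphenoxy)-3-[(tert-butyldiphenylsilyl)oxy]propoxy}(tert-butyl)dimethylsilane; 19 2-(benzyloxy)-N-methoxy-N-methylacetamide
Product: 22 2-(benzyloxy)-1-[4-({(1R,2S)-1-[4-(benzyloxy)-3-methoxyphenyl]-1-[(tert-butyldimethylsilyl)oxy]-3-[(tert-butyldiphenylsilyl)oxy]propan-2-yl}oxy)-3,5-dimethoxyphenyl]ethan-1-one, via aryllithium 20 (not isolated), via lithium hemiaminal chelate 21 (not isolated)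
Conditions: n-BuLi, THF, −78 °C; then 19, −78 °C to −40 °C; aq. NH4Cl
Reagents that add atoms: none
Why: Bromine–lithium exchange on an electron-rich aryl bromide followed by Weinreb ketone synthesis; the chelated tetrahedral adduct 21 survives until work-up, so no tertiary alcohol forms, and the molecule has no acidic hydrogen at this stage.

Step 13
Reactants: 22 2-(benzyloxy)-1-[4-({(1R,2S)-1-[4-(benzyloxy)-3-methoxyphenyl]-1-[(tert-butyldimethylsilyl)oxy]-3-[(tert-butyldiphenylsilyl)oxy]propan-2-yl}oxy)-3,5-dimethoxyphenyl]ethan-1-one
Product: 23 1-[4-({(1R,2S)-1-[(tert-butyldimethylsilyl)oxy]-3-[(tert-butyldiphenylsilyl)oxy]-1-(4-hydroxy-3-methoxyphenyl)propan-2-yl}oxy)-3,5-dimethoxyphenyl]-2-hydroxyethan-1-one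
Conditions: H2 (1 atm), Pd(OH)2/C, EtOAc, rt
Reagents that add atoms: none
Why: Hydrogenolysis of the aryl benzyl ether and the α-benzyloxy ketone; the electron-rich aryl ketone is reduced much more slowly than benzyl ethers are cleaved, and the C7–O bond is protected as its silyl ether.

Step 14
Reactants: 23 1-[4-({(1R,2S)-1-[(tert-butyldimethylsilyl)oxy]-3-[(tert-butyldiphenylsilyl)oxy]-1-(4-hydroxy-3-methoxyphenyl)propan-2-yl}oxy)-3,5-dimethoxyphenyl]-2-hydroxyethan-1-one
Product: 24 1-[4-({(1R,2S)-1,3-dihydroxy-1-(4-hydroxy-3-methoxyphenyl)propan-2-yl}oxy)-3,5-dimethoxyphenyl]-2-hydroxyethan-1-one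
Conditions: Bu4NF, AcOH, THF, 0 °C to rt
Reagents that add atoms: none
Why: Fluoride-induced cleavage of both silyl ethers; the acetic acid buffer keeps the medium near neutral, so neither the C7 carbinol (acid) nor the α-hydroxy ketone and phenol (base) are stressed, and C7 and C8 are untouched.

## Compound list

1 | 4-bromo-2,6-dimethoxyphenol | COc1cc(Br)cc(OC)c1O | starting material
2 | ethyl bromoacetate | CCOC(=O)CBr | starting material
3 | ethyl 2-(4-bromo-2,6-dimethoxyphenoxy)acetate | CCOC(=O)COc1c(OC)cc(Br)cc1OC | intermediate
4 | 4-(benzyloxy)-3-methoxybenzaldehyde (O-benzylvanillin) | COc1cc(C=O)ccc1OCc1ccccc1 | starting material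
5 | lithium enolate of 3 (not isolated) | [Li+].CCOC([O-])=COc1c(OC)cc(Br)cc1OC | intermediate
6 | ethyl 3-[4-(benzyloxy)-3-methoxyphenyl]-2-(4-bromo-2,6-dimethoxyphenoxy)-3-hydroxypropanoate (racemic, syn/anti mixture) | COc1cc(C(O)C(C(=O)OCC)Oc2c(OC)cc(Br)cc2OC)ccc1OCc1ccccc1 | intermediate
7 | ethyl 3-[4-(benzyloxy)-3-methoxyphenyl]-2-(4-bromo-2,6-dimethoxyphenoxy)-3-[(methylsulfonyl)oxy]propanoate (not isolated) | COc1cc(C(OS(C)(=O)=O)C(C(=O)OCC)Oc2c(OC)cc(Br)cc2OC)ccc1OCc1ccccc1 | intermediate
8 | ethyl (2Z)-3-[4-(benzyloxy)-3-methoxyphenyl]-2-(4-bromo-2,6-dimethoxyphenoxy)prop-2-enoate | COc1cc(/C=C(/C(=O)OCC)Oc2c(OC)cc(Br)cc2OC)ccc1OCc1ccccc1 | intermediate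
9 | (2Z)-3-[4-(benzyloxy)-3-methoxyphenyl]-2-(4-bromo-2,6-dimethoxyphenoxy)prop-2-enoic acid | COc1cc(/C=C(/C(=O)O)Oc2c(OC)cc(Br)cc2OC)ccc1OCc1ccccc1 | intermediate
10 | (2R)-3-[4-(benzyloxy)-3-methoxyphenyl]-2-(4-bromo-2,6-dimethoxyphenoxy)propanoic acid | COc1cc(C[C@H](C(=O)O)Oc2c(OC)cc(Br)cc2OC)ccc1OCc1ccccc1 | intermediate
11 | (2R)-3-[4-(benzyloxy)-3-methoxyphenyl]-2-(4-bromo-2,6-dimethoxyphenoxy)propan-1-ol | COc1cc(C[C@H](CO)Oc2c(OC)cc(Br)cc2OC)ccc1OCc1ccccc1 | intermediate
12 | tert-butyl{[(2R)-3-[4-(benzyloxy)-3-methoxyphenyl]-2-(4-bromo-2,6-dimethoxyphenoxy)propyl]oxy}diphenylsilane | COc1cc(C[C@H](CO[Si](c2ccccc2)(c2ccccc2)C(C)(C)C)Oc2c(OC)cc(Br)cc2OC)ccc1OCc1ccccc1 | intermediate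
13 | (1RS,2S)-1-[4-(benzyloxy)-3-methoxyphenyl]-2-(4-bromo-2,6-dimethoxyphenoxy)-3-[(tert-butyldiphenylsilyl)oxy]propan-1-ol (not isolated) | COc1cc(C(O)[C@H](CO[Si](c2ccccc2)(c2ccccc2)C(C)(C)C)Oc2c(OC)cc(Br)cc2OC)ccc1OCc1ccccc1 | intermediate
14 | (2S)-1-[4-(benzyloxy)-3-methoxyphenyl]-2-(4-bromo-2,6-dimethoxyphenoxy)-3-[(tert-butyldiphenylsilyl)oxy]propan-1-one | COc1cc(C(=O)[C@H](CO[Si](c2ccccc2)(c2ccccc2)C(C)(C)C)Oc2c(OC)cc(Br)cc2OC)ccc1OCc1ccccc1 | intermediate
15 | (1R,2S)-1-[4-(benzyloxy)-3-methoxyphenyl]-2-(4-bromo-2,6-dimethoxyphenoxy)-3-[(tert-butyldiphenylsilyl)oxy]propan-1-ol | COc1cc([C@@H](O)[C@H](CO[Si](c2ccccc2)(c2ccccc2)C(C)(C)C)Oc2c(OC)cc(Br)cc2OC)ccc1OCc1ccccc1 | intermediate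
16 | {(1R,2S)-1-[4-(benzyloxy)-3-methoxyphenyl]-2-(4-bromo-2,6-dimethoxyphenoxy)-3-[(tert-butyldiphenylsilyl)oxy]propoxy}(tert-butyl)dimethylsilane | COc1cc([C@@H](O[Si](C)(C)C(C)(C)C)[C@H](CO[Si](c2ccccc2)(c2ccccc2)C(C)(C)C)Oc2c(OC)cc(Br)cc2OC)ccc1OCc1ccccc1 | intermediate
17 | benzyloxyacetyl chloride | O=C(Cl)COCc1ccccc1 | starting material
18 | N,O-dimethylhydroxylamine hydrochloride | CNOC.Cl | starting material
19 | 2-(benzyloxy)-N-methoxy-N-methylacetamide | CON(C)C(=O)COCc1ccccc1 | intermediate
20 | aryllithium from 16, lithium in place of bromine at C1' (not isolated) | COc1cc([C@@H](O[Si](C)(C)C(C)(C)C)[C@H](CO[Si](c2ccccc2)(c2ccccc2)C(C)(C)C)Oc2c(OC)cc([Li])cc2OC)ccc1OCc1ccccc1 | intermediate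
21 | lithium alkoxide of the N-methoxy-N-methyl hemiaminal formed from 20 and 19 (not isolated) | COc1cc([C@@H](O[Si](C)(C)C(C)(C)C)[C@H](CO[Si](c2ccccc2)(c2ccccc2)C(C)(C)C)Oc2c(OC)cc(C(O[Li])(COCc3ccccc3)N(C)OC)cc2OC)ccc1OCc1ccccc1 | intermediate
22 | 2-(benzyloxy)-1-[4-({(1R,2S)-1-[4-(benzyloxy)-3-methoxyphenyl]-1-[(tert-butyldimethylsilyl)oxy]-3-[(tert-butyldiphenylsilyl)oxy]propan-2-yl}oxy)-3,5-dimethoxyphenyl]ethan-1-one | COc1cc([C@@H](O[Si](C)(C)C(C)(C)C)[C@H](CO[Si](c2ccccc2)(c2ccccc2)C(C)(C)C)Oc2c(OC)cc(C(=O)COCc3ccccc3)cc2OC)ccc1OCc1ccccc1 | intermediate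
23 | 1-[4-({(1R,2S)-1-[(tert-butyldimethylsilyl)oxy]-3-[(tert-butyldiphenylsilyl)oxy]-1-(4-hydroxy-3-methoxyphenyl)propan-2-yl}oxy)-3,5-dimethoxyphenyl]-2-hydroxyethan-1-one | COc1cc([C@@H](O[Si](C)(C)C(C)(C)C)[C@H](CO[Si](c2ccccc2)(c2ccccc2)C(C)(C)C)Oc2c(OC)cc(C(=O)CO)cc2OC)ccc1O | intermediate
24 | 1-[4-({(1R,2S)-1,3-dihydroxy-1-(4-hydroxy-3-methoxyphenyl)propan-2-yl}oxy)-3,5-dimethoxyphenyl]-2-hydroxyethan-1-one (CNP0282675.1) | COc1cc([C@@H](O)[C@H](CO)Oc2c(OC)cc(C(=O)CO)cc2OC)ccc1O | target

## Step count and least certain steps

Total step count: 14. Longest linear sequence: 13 (steps 1–10 and 12–14, from 1 and 2); step 11 is a one-step branch.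

**Step 5 (key step).** Turnover may be slow or enantioface discrimination poor. The 2,6-dimethoxy-substituted aryloxy group is bulkier and differently oriented than the aryloxy groups on which the catalyst class is documented, and an ortho methoxy oxygen may compete with the alkene for the metal. Residual E acid would lower the enantiomeric purity further. Fallback (resolution in place of asymmetric catalysis): acid 9 is hydrogenated without induction over the achiral cationic complex [Rh(cod)(dppb)]BF4 (dppb = 1,4-bis(diphenylphosphino)butane; H2, MeOH, Et3N) to the racemic 3-[4-(benzyloxy)-3-methoxyphenyl]-2-(4-bromo-2,6-dimethoxyphenoxy)propanoic acid F1. This is crystallised with 1-phenylethylamine (whichever enantiomer gives the less soluble salt of the 2R acid) to the 1-phenylethylammonium (2R)-carboxylate F2. Acidification returns the route at 10. Scalemic 10 from step 5 could be upgraded through the same salt.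

**Step 8.** Three processes are most likely to interfere: loss of the C8 proton from the C7 cation (enol ether formation, which erases C8); sluggish hydride abstraction, because the β-aryloxy group destabilises the cation; and partial epimerisation of C8 in ketone 14. Fallback (two-electron oxidation of the free phenol through a quinone methide, in place of hydride abstraction from the ether):

- From 12 the benzyl ether is cleaved with BCl3 and pentamethylbenzene (CH2Cl2, −78 °C) to 4-{(2R)-2-(4-bromo-2,6-dimethoxyphenoxy)-3-[(tert-butyldiphenylsilyl)oxy]propyl}-2-methoxyphenol F3.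
- Ag2O (CH2Cl2, rt) oxidises it to the quinone methide 4-{(2R)-2-(4-bromo-2,6-dimethoxyphenoxy)-3-[(tert-butyldiphenylsilyl)oxy]propylidene}-2-methoxycyclohexa-2,5-dien-1-one F4, used in solution.
- Hydration in aqueous THF gives 4-{(1RS,2S)-2-(4-bromo-2,6-dimethoxyphenoxy)-3-[(tert-butyldiphenylsilyl)oxy]-1-hydroxypropyl}-2-methoxyphenol F5.
- Selective O-benzylation of the phenol (BnBr, K2CO3, acetone) rejoins the route at 13, which Dess–Martin periodinane (or the second half of step 8) converts into 14.

**Step 9.** Facial selectivity may be poor if the weakly basic, doubly flanked aryl ether oxygen does not hold zinc in a chelate; the polar Felkin–Anh pathway would then leak threo alcohol. Fallback (catalyst control in place of substrate control): ketone 14 is reduced with BH3·SMe2 and (R)-2-methyl-CBS-oxazaborolidine. This is the antipode expected to give 7R if ring A behaves as the large substituent, which would be confirmed on small scale. The route is rejoined at 15; no new compound arises (line F0).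

**Step 3.** An E/Z mixture may form, since the elimination is not stereospecific and the bulky aryloxy group may weaken the usual preference; only the Z acid is a valid substrate for step 5. Fallback (thermodynamic Perkin-type condensation in place of aldol and elimination): ester 3 is saponified (LiOH, aqueous THF) to 2-(4-bromo-2,6-dimethoxyphenoxy)acetic acid F6. This is condensed with aldehyde 4 in Ac2O/Et3N at 110 °C; the reversible anhydride aldol and elimination should give the acid with ring A trans to the carboxyl group. After aqueous work-up this is 9, where the route is rejoined.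

**Step 12.** Proton transfer from the α-methylene of amide 19 to aryllithium 20 (giving the debrominated arene), or incomplete halogen–lithium exchange, may occur. Fallback (aldehyde addition and oxidation in place of acyl substitution): 20, generated from 16 as before, is added to purchased benzyloxyacetaldehyde to give 2-(benzyloxy)-1-[4-({(1R,2S)-1-[4-(benzyloxy)-3-methoxyphenyl]-1-[(tert-butyldimethylsilyl)oxy]-3-[(tert-butyldiphenylsilyl)oxy]propan-2-yl}oxy)-3,5-dimethoxyphenyl]ethan-1-ol F7 as a mixture of C7' epimers. Dess–Martin oxidation returns the route at 22.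

## Further compounds

F1 | step 5 | rac-3-[4-(benzyloxy)-3-methoxyphenyl]-2-(4-bromo-2,6-dimethoxyphenoxy)propanoic acid | COc1cc(CC(C(=O)O)Oc2c(OC)cc(Br)cc2OC)ccc1OCc1ccccc1
F2 | step 5 | 1-phenylethylammonium (2R)-3-[4-(benzyloxy)-3-methoxyphenyl]-2-(4-bromo-2,6-dimethoxyphenoxy)propanoate (the structure does not show the hand of the amine) | COc1cc(C[C@H](C(=O)[O-])Oc2c(OC)cc(Br)cc2OC)ccc1OCc1ccccc1.CC([NH3+])c1ccccc1
F3 | step 8 | 4-{(2R)-2-(4-bromo-2,6-dimethoxyphenoxy)-3-[(tert-butyldiphenylsilyl)oxy]propyl}-2-methoxyphenol | COc1cc(C[C@H](CO[Si](c2ccccc2)(c2ccccc2)C(C)(C)C)Oc2c(OC)cc(Br)cc2OC)ccc1O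
F4 | step 8 | 4-{(2R)-2-(4-bromo-2,6-dimethoxyphenoxy)-3-[(tert-butyldiphenylsilyl)oxy]propylidene}-2-methoxycyclohexa-2,5-dien-1-one | COC1=CC(=C[C@H](CO[Si](c2ccccc2)(c2ccccc2)C(C)(C)C)Oc2c(OC)cc(Br)cc2OC)C=CC1=O
F5 | step 8 | 4-{(1RS,2S)-2-(4-bromo-2,6-dimethoxyphenoxy)-3-[(tert-butyldiphenylsilyl)oxy]-1-hydroxypropyl}-2-methoxyphenol | COc1cc(C(O)[C@H](CO[Si](c2ccccc2)(c2ccccc2)C(C)(C)C)Oc2c(OC)cc(Br)cc2OC)ccc1O
F0 | step 9 | none | none
F6 | step 3 | 2-(4-bromo-2,6-dimethoxyphenoxy)acetic acid | OC(=O)COc1c(OC)cc(Br)cc1OC
F7 | step 12 | 2-(benzyloxy)-1-[4-({(1R,2S)-1-[4-(benzyloxy)-3-methoxyphenyl]-1-[(tert-butyldimethylsilyl)oxy]-3-[(tert-butyldiphenylsilyl)oxy]propan-2-yl}oxy)-3,5-dimethoxyphenyl]ethan-1-ol (C7' epimers) | COc1cc([C@@H](O[Si](C)(C)C(C)(C)C)[C@H](CO[Si](c2ccccc2)(c2ccccc2)C(C)(C)C)Oc2c(OC)cc(C(O)COCc3ccccc3)cc2OC)ccc1OCc1ccccc1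
A1 | alternative 1 | (4R,5S)-acetonide of the 2,6-dimethoxyphenyl ether with the ring A phenol as triisopropylsilyl ether | COc1cc([C@H]2OC(C)(C)OC[C@@H]2Oc2c(OC)cccc2OC)ccc1O[Si](C(C)C)(C(C)C)C(C)C
A2 | alternative 1 | C1' pinacol boronate of A1 | COc1cc([C@H]2OC(C)(C)OC[C@@H]2Oc2c(OC)cc(B3OC(C)(C)C(C)(C)O3)cc2OC)ccc1O[Si](C(C)C)(C(C)C)C(C)C
A3 | alternative 1 | acetoxyacetyl chloride | CC(=O)OCC(=O)Cl
A4 | alternative 1 | protected target with the acetoxyacetyl group at C1' | COc1cc([C@H]2OC(C)(C)OC[C@@H]2Oc2c(OC)cc(C(=O)COC(C)=O)cc2OC)ccc1O[Si](C(C)C)(C(C)C)C(C)C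
A5 | alternative 2 | Z aryl enol ether with ring B ketone as dimethyl ketal, all hydroxyls as tert-butyldimethylsilyl ethers | COc1cc(/C=C(/CO[Si](C)(C)C(C)(C)C)Oc2c(OC)cc(C(OC)(OC)CO[Si](C)(C)C(C)(C)C)cc2OC)ccc1O[Si](C)(C)C(C)(C)C
A6 | alternative 2 | protected erythro 7R,8S alcohol | COc1cc([C@@H](O)[C@H](CO[Si](C)(C)C(C)(C)C)Oc2c(OC)cc(C(OC)(OC)CO[Si](C)(C)C(C)(C)C)cc2OC)ccc1O[Si](C)(C)C(C)(C)C
A7 | alternative 3 | 2-(4-bromo-2,6-dimethoxyphenoxy)-1-{3-methoxy-4-[(triisopropylsilyl)oxy]phenyl}ethan-1-one | COc1cc(C(=O)COc2c(OC)cc(Br)cc2OC)ccc1O[Si](C(C)C)(C(C)C)C(C)C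
A8 | alternative 3 | Z trimethylsilyl enol ether of A7 | COc1cc(/C(O[Si](C)(C)C)=C/Oc2c(OC)cc(Br)cc2OC)ccc1O[Si](C(C)C)(C(C)C)C(C)C
A9 | alternative 3 | formaldehyde | C=O
A10 | alternative 3 | C8-configured α-aryloxy β-hydroxy ketone | COc1cc(C(=O)[C@H](CO)Oc2c(OC)cc(Br)cc2OC)ccc1O[Si](C(C)C)(C(C)C)C(C)C
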